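The complex with one exchanged is the product you want, the lowest rung above the start on a ladder that incoming ligand climbs and leaving ligand descends, so the question is how far up to charge the flask.

common to all: starting complex 0.010 M
- grey: incoming ligand 15 mM; protic impurity 1 mM; capture agent 0.50 mM; run made earlier
- blue: incoming ligand 60 mM; protic impurity 1 mM; capture agent 0.50 mM; run made earlier
- flask: incoming ligand 30.0 mM; protic impurity 1.00 mM; capture agent 0.500 mM; time 6.0 h

- grey (time / h: complex with one exchanged / %, complex with three exchanged / %): 0.500: 56.0, 1.6; 0.833: 57.1, 1.0; 1.33: 56.9, 0.9; 2.00: 55.9, 0.8; 4.00: 55.0, 1.0; 6.00: 55.2, 1.1
- blue (time / h: complex with one exchanged / %, complex with three exchanged / %): 0.417: 46.4, 15.3; 1.33: 45.2, 14.9; 2.00: 44.8, 14.9; 3.00: 44.6, 14.7; 5.00: 44.3, 14.9; 6.00: 45.4, 14.5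

(standard deviation of a reading: 0.3 percentage points)

1. equivalents of incoming ligand to starting complex, everything else as given, that leave most complex with one exchanged at 6.0 h
2. the amount of complex with one exchanged then, in percent of the starting complex charged
3. the amount of complex with one exchanged with the amounts as given

- the earlier runs were read with a standard deviation of 0.3 percentage points
- steps under discussion: starting complex + incoming ligand <-> leaving ligand + complex with one exchanged; complex with one exchanged + incoming ligand <-> leaving ligand + complex with two exchanged; complex with two exchanged + incoming ligand <-> leaving ligand + complex with three exchanged; protic impurity + incoming ligand -> quenched reagent; complex with two exchanged + capture agent -> trapped intermediate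

Turn the time first. By hand the ladder should stop moving once each exchange has equilibrated, and the one-exchanged complex reads 56.0% at 0.500 h and 55.2% at 6.00 h in the grey run, 46.4% at 0.417 h and 45.4% at 6.00 h in the blue run, so I treat both runs as thermodynamic control. Then each rung's share goes as a power of the ratio u = c(incoming ligand)/c(leaving ligand), and, as for any such partition sum, the first rung peaks where the mean number of exchanges per untrapped complex equals one.

Turn the capture agent next. If its whole charge ends as trapped intermediate, it removes that much complex and has released two leaving ligands for each, so in this flask the share of complex with one exchanged peaks at a target leaving ligand, c(starting complex) + c(capture agent) = 10.5 mM. Turning the starting complex moves this target by the same amount. The protic impurity, assumed to take incoming ligand one for one, adds its 1.00 mM to the charge needed.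

Turning the incoming ligand moves u. At the peak the charge has to cover the target, the impurity's share and the free incoming ligand, and the runs show what a larger charge does: from 15 mM to 60 mM the one-exchanged complex reads 55.2% and then 45.4%, the three-exchanged 1.1% and then 14.5%. The charge at the peak still needs the step constants.

The forecast reads these from the two runs, says “the one-exchanged fraction of the untrapped 9.5 mM peaks” at u near 1.02, and gives 2.2 equiv, 58% at that charge, and 56.5% as charged.

The flask gives 2.24 equiv, 57.9% and 56.6%.

    starting complex + incoming ligand ⇌ leaving ligand + complex with one exchanged (K = 2.80, k = 0.110 /M/s)
    complex with one exchanged + incoming ligand ⇌ leaving ligand + complex with two exchanged (K = 0.240, k = 0.0400 /M/s)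
    complex with two exchanged + incoming ligand ⇌ leaving ligand + complex with three exchanged (K = 0.180, k = 0.240 /M/s)
    protic impurity + incoming ligand → quenched reagent (k = 0.640 /M/s)
    complex with two exchanged + capture agent → trapped intermediate (k = 0.210 /M/s)

The flask as charged ends with 0.0120 M of leaving ligand, above the target, which puts its mean at 1.16 exchanges per untrapped complex, just past the peak, with 56.6% against 57.9%. A neighbouring flask charged with 0.12 M of incoming ligand has the same target but ends with 0.0198 M of leaving ligand, a mean of 1.98. There the complex with two exchanged holds the most, 34.0%, and the complex with one exchanged falls to 28.3%.

Readings and results are simulated with made-up constants, noise included.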